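**Remark on the chemistry (assumption):** the sense of induction of the chiral acid in the key step cannot be assigned in advance; the route is written for whichever antipode delivers the 2S product.

## Analysis of the target

The target 15 is (2S)-5-hydroxy-7-(3-methylbut-2-enyloxy)-8-(3-methylbut-2-enyl)flavanone, a chroman-4-one in which benzo ring A is fused to dihydropyranone ring C and an unsubstituted phenyl ring B sits on C2. Ring A is a fully differentiated phloroglucinol with a free hydroxyl at C5 hydrogen-bonded to the C4 carbonyl, hydrogen at C6, an O-prenyl ether at C7 and a C-prenyl group at C8 next to the ring oxygen O1. The only stereocentre is C2 (S), a benzylic ether carbon β to the ketone; no neighbouring centre can relay stereochemistry to it, and it is erased whenever base opens ring C to the 2'-hydroxychalcone. The two trisubstituted alkenes rule out hydrogenation, strong protic or Lewis acids (hydration, closure of the ortho-prenylphenol to a chroman, cleavage of the allylic aryl ether) and electrophiles such as carbenoids, and the aryl prenyl ether rearranges on strong heating. The difficulty is therefore twofold: three oxygens and a C-prenyl group must be placed on ring A with full regiocontrol, and an isolated stereocentre must be created under conditions the prenyl groups tolerate. The strategy rests on the fact that ring C is attached to ring A only through O1 and C4, while C2 with its phenyl group and C3 are the two carbons of styrene. O1–C8a–C4a–C4 is then the heterodiene of an ortho-quinone methide, and C4, a formyl carbon that keeps one alkoxy group, is already close to the ketone oxidation level.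

## Retrosynthetic reasoning

**15 ⇒ 14.** The last disconnection is the O5–Si bond. O5 has to be masked until the end: in the ring-forming step only the oxygen next to the C-prenyl group may become O1, and a free electron-rich phenol would not survive the oxidation at C4. A silyl ether is chosen because it can be removed without base, so C2 is not endangered.

**14 ⇒ 13 ⇒ 12.** No skeletal bond is cut here; the C4 oxidation state is traced back from ketone to carbinol to methyl ether. The methyl ether is what the ring-forming step delivers, so the forward task is a solvolysis at the very ionisable C4 position followed by a mild alcohol oxidation. Both leave C2 untouched.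

**12 ⇒ 7 + 8 + 9.** Ring C is cut at O1–C2 and C3–C4, a retro-hetero-Diels–Alder. This is the only cut that removes the whole ring and the stereocentre in one operation and ends in an achiral benzaldehyde (7), a commodity alkene (8) and a C1 reagent (9). Cuts at C4–C4a or C2–C3 would leave a chiral fragment to be made separately. The forward reaction must form acetal 10, ionise it to the cation corresponding to quinone methide 11, and add 8 with control of the C2 configuration.

**7 ⇒ 6.** The O–Si bond on the hydroxyl remote from the C-prenyl group is cut. The forward step has to distinguish two hydroxyls that both flank the formyl group; only sterics differ (hydrogen versus prenyl as the other neighbour).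

**6 ⇒ 3.** The aryl–prenyl C–C bond is traced back to an O-prenyl ether by a para-Claisen–Cope shift through dienones 4 and 5. This shift places the prenyl group para to the oxygen it leaves and ortho to the hydroxyl that was free all along. That is exactly the relation between C8-prenyl, the future O1 and the future O5, and it avoids a direct, poorly selective C-alkylation.

**3 ⇒ 1 + 2.** Two aryl O–C bonds are cut. Forward, a double O-alkylation of 1 with 2 is needed in which the third hydroxyl is spared by its hydrogen bond to the formyl group.

## Alternatives that were turned down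

**Alternative 1:** Flavone A1 is disconnected at C4a–C4, C4–C3 and O1–C2 into iodophenol A2 , phenylacetylene A3 and carbon monoxide A4 as the C4 carbonyl source.
- **Forward key step:** PdCl2(PPh3)2 and CuI under an atmosphere of A4 with a secondary amine; carbonylative coupling of A2 with A3 followed by 6-endo closure of the phenol onto the ynone gives A1.
- **For:** the ring-forming reaction is established, convergent, and delivers C4 directly as the ketone. On precedent for ring closure it is stronger than the chosen step.
- **Against:** A1 is flat at C2. The stereocentre would need a separate enantioselective 1,4-reduction of the C2=C3 bond in the presence of two prenyl alkenes, which excludes hydrogenation and is itself not secured. A2 is a pentasubstituted arene whose iodination must choose between two free ring positions. The acetal protecting group must later be removed with acid next to the prenyl groups, and 5-exo closure to an aurone competes.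
- **Comparison:** the chosen strategy offers ring and stereocentre in one step from a simpler aromatic precursor, at the price of a less precedented key step.

**Alternative 2:** Flavanone A5 is disconnected at C2–C3, back to diazoketone A6 , which carries a benzyl ether on the oxygen that becomes O1.
- **Forward key step:** Rh2(PTTL)4 (enantiomer chosen for the configuration of A5), the dirhodium tetrakis(N-phthaloyl-tert-leucinate) complex of divalent rhodium, turns A6 into a carbenoid that inserts into the benzylic ether C–H bond and so gives A5.
- **For:** ring, stereocentre and the ketone oxidation level are obtained at once. After the key step only a deacetylation remains, which is shorter than the three steps after the key step of the chosen route.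
- **Against:** an acceptor-only carbenoid is unselective. Both prenyl alkenes are good cyclopropanation partners, and the adjacent ether oxygen invites oxonium ylide formation with a 1,2-benzyl shift to a benzofuranone. The required six-membered insertion is the less favoured mode. A6 sits on a doubly ortho-substituted, electron-rich benzoyl unit that is laborious to make.
- **Comparison:** the chosen strategy uses no high-energy intermediate, and the substrate's own alkenes are poorer partners than the alkene added in excess.

**Alternative 3:** Flavanone A7 , which is identical with 14, is disconnected at C4–C4a to the chiral aryloxy acid A8 .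
- **Forward key step:** the acid chloride of A8 in a fluorinated alcohol, or its mixed trifluoroacetic anhydride at low temperature, acylates the one free position ortho to the aryloxy oxygen (the future C4a) and closes ring C to A7.
- **For:** the stereocentre of A8 would come from routine asymmetric reduction and an inverting etherification. On stereochemical certainty this route is stronger than the chosen one. It also joins the main route one step before the target.
- **Against:** acylium conditions threaten the prenyl alkenes and the allylic aryl ether. The benzylic aryl ether of A8 can ionise or eliminate under acid, which would erode C2. Its aryl part needs three differentiated oxygens and a C-prenyl group assembled without the directing formyl group, so the sequence is longer.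
- **Comparison:** the chosen strategy is shorter and more convergent and runs under weak acid; what it gives up is a stereocentre set by known chemistry.

Key step: step 4

## Route

**Step 1**
Reactants: 1 2,4,6-trihydroxybenzaldehyde; 2 prenyl bromide (1-bromo-3-methylbut-2-ene)
Product: 3 2-hydroxy-4,6-bis(3-methylbut-2-enyloxy)benzaldehyde
Conditions: 2 (2.2 equiv), K2CO3 (2.5 equiv), acetone, reflux
Reagents that add atoms: none
Why: Williamson O-alkylation; the non-chelated 4-hydroxyl reacts first, one of the two chelated hydroxyls second, and the last is held back by its hydrogen bond to the formyl group, while carbonate in acetone favours O- over C-alkylation of the formyl-deactivated ring.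

**Step 2**
Reactants: 3 2-hydroxy-4,6-bis(3-methylbut-2-enyloxy)benzaldehyde
Product: 6 2,6-dihydroxy-3-(3-methylbut-2-enyl)-4-(3-methylbut-2-enyloxy)benzaldehyde, via ortho-dienone 4 (not isolated), via para-dienone 5 (not isolated)
Conditions: Eu(fod)3 (10 mol%), CHCl3, 60 °C
Reagents that add atoms: none
Why: Lanthanide-catalysed para-Claisen–Cope rearrangement, known for aryl prenyl ethers flanked by a carbonyl group (5-O-prenylflavanones to 8-prenylflavanones); Eu(fod)3 (tris(6,6,7,7,8,8,8-heptafluoro-2,2-dimethyloctane-3,5-dionato)europium) chelated between the formyl oxygen and the O6 ether accelerates the [3,3] shift of that prenyl group alone to C5 (4), a Cope shift carries it to C3 para to the freed oxygen (5), and enolisation gives 6. The O4 ether is not chelated and should stay in place.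

**Step 3**
Reactants: 6 2,6-dihydroxy-3-(3-methylbut-2-enyl)-4-(3-methylbut-2-enyloxy)benzaldehyde
Product: 7 6-(tert-butyldimethylsilyloxy)-2-hydroxy-3-(3-methylbut-2-enyl)-4-(3-methylbut-2-enyloxy)benzaldehyde
Conditions: TBSCl (1.05 equiv), imidazole (2.2 equiv), CH2Cl2, −20 → 0 °C
Reagents that add atoms: tert-butyldimethylsilyl chloride, CC(C)(C)[Si](C)(C)Cl
Why: Imidazole-promoted silylation of a phenol; the C6 hydroxyl has only hydrogen on its other side whereas the C2 hydroxyl is buttressed by the C3 prenyl group, so the bulky silyl chloride should react at O6, and the remaining hydroxyl is then locked in the hydrogen bond to the carbonyl and resists a second silylation.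

**Step 4**
Reactants: 7 6-(tert-butyldimethylsilyloxy)-2-hydroxy-3-(3-methylbut-2-enyl)-4-(3-methylbut-2-enyloxy)benzaldehyde; 8 styrene; 9 trimethyl orthoformate
Product: 12 (2S,4S)-5-(tert-butyldimethylsilyloxy)-4-methoxy-7-(3-methylbut-2-enyloxy)-8-(3-methylbut-2-enyl)-2-phenylchroman, via dimethyl acetal 10 (not isolated), via α-methoxy ortho-quinone methide 11 (not isolated)
Conditions: 8 (5 equiv), 9 (2 equiv), chiral imidodiphosphoric acid [(ArO)2P(O)]2NH with (ArO)2 = 3,3'-bis(2,4,6-triethylphenyl)-1,1'-binaphthyl-2,2'-diolate (5 mol%, the antipode that furnishes the 2S configuration), 5 Å MS, toluene, 0 °C → rt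
Reagents that add atoms: none
Why: Proposed new method: the acid converts 7 and 9 into acetal 10, which loses methanol to the oxocarbenium ion that is O-protonated 11, held as a contact ion pair whose chiral anion is also hydrogen-bonded to the C2 phenol; the CH2 terminus of 8 attacks the methide carbon (C3–C4) and the phenol oxygen closes onto the developing benzylic cation (O1–C2) in a polar, inverse-demand hetero-Diels–Alder addition that may be asynchronous-concerted or stepwise. The closest known reaction types are the racemic acid-catalysed three-component synthesis of 4-alkoxyflavans from salicylaldehydes, orthoformates and styrenes, and the asymmetric intramolecular cycloaddition of salicylaldehyde-derived alkoxy ortho-quinone methides onto tethered alkenes under confined chiral phosphorus acids; enantiocontrol in the intermolecular reaction with unfunctionalised styrene has not been shown. Ring C, the six-membered pyran, closes in the [4+2] mode or, in the stepwise limit, by six-membered capture of the C2 cation by the anion-bound phenol oxygen. C2 is set by the chiral anion, which must shield one face of the planar heterodiene and fix the endo or exo placement of the styrene phenyl group in its pocket; C4 needs no control because it becomes the carbonyl carbon, so either C4 epimer serves. Regiochemistry follows from polarity: the nucleophilic CH2 goes to the electrophilic methide carbon and the phenyl-stabilised cation to oxygen. Site selectivity on ring A is secured by the silyl ether, which leaves only the hydroxyl next to the C-prenyl group able to form the quinone methide. Chemoselectivity over the two prenyl alkenes rests on the excess of 8, dilution of 7 and the hindrance of trisubstituted alkenes towards a doubly ortho-substituted cation, and the weak acid is not expected to protonate the prenyl groups or close the ortho-prenylphenol to a chroman.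

**Step 5**
Reactants: 12 (2S,4S)-5-(tert-butyldimethylsilyloxy)-4-methoxy-7-(3-methylbut-2-enyloxy)-8-(3-methylbut-2-enyl)-2-phenylchroman
Product: 13 (2S)-5-(tert-butyldimethylsilyloxy)-7-(3-methylbut-2-enyloxy)-8-(3-methylbut-2-enyl)-2-phenylchroman-4-ol (C4 not controlled)
Conditions: PPTS (0.2 equiv), THF/H2O (4:1), rt
Reagents that add atoms: water, O
Why: Acid-catalysed SN1 exchange of a benzylic ether; C4 ionises readily because the cation is stabilised by O1, O5 and O7, and water in large excess captures it. C2 is not involved and keeps its configuration.

**Step 6**
Reactants: 13 (2S)-5-(tert-butyldimethylsilyloxy)-7-(3-methylbut-2-enyloxy)-8-(3-methylbut-2-enyl)-2-phenylchroman-4-ol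
Product: 14 (2S)-5-(tert-butyldimethylsilyloxy)-7-(3-methylbut-2-enyloxy)-8-(3-methylbut-2-enyl)-2-phenylchroman-4-one
Conditions: Dess–Martin periodinane (1.3 equiv), pyridine (3 equiv), CH2Cl2, 0 °C → rt
Reagents that add atoms: none
Why: Dess–Martin oxidation of a secondary benzylic alcohol; the reagent leaves trisubstituted alkenes and silyl ethers alone, pyridine buffers the acetic acid released so the acid-labile carbinol does not ionise, and the silyl group keeps the electron-rich phenol from being oxidised.

**Step 7**
Reactants: 14 (2S)-5-(tert-butyldimethylsilyloxy)-7-(3-methylbut-2-enyloxy)-8-(3-methylbut-2-enyl)-2-phenylchroman-4-one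
Product: 15 (2S)-5-hydroxy-7-(3-methylbut-2-enyloxy)-8-(3-methylbut-2-enyl)-2-phenylchroman-4-one
Conditions: HF·pyridine, pyridine, THF, 0 °C
Reagents that add atoms: none
Why: Fluoride cleavage of an aryl silyl ether, made easy by the peri carbonyl group; the slightly acidic medium avoids the phenoxide and enolate conditions under which a flavanone opens to the chalcone and racemises at C2, and neither prenyl group should react.

## Compound list

1 | 2,4,6-trihydroxybenzaldehyde | O=Cc1c(O)cc(O)cc1O | starting material
2 | prenyl bromide (1-bromo-3-methylbut-2-ene) | CC(C)=CCBr | starting material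
3 | 2-hydroxy-4,6-bis(3-methylbut-2-enyloxy)benzaldehyde | O=Cc1c(O)cc(OCC=C(C)C)cc1OCC=C(C)C | intermediate
4 | ortho-dienone: 2-hydroxy-5-(2-methylbut-3-en-2-yl)-4-(3-methylbut-2-enyloxy)-6-oxocyclohexa-1,3-diene-1-carbaldehyde (racemic, transient) | O=CC1=C(O)C=C(OCC=C(C)C)C(C(C)(C)C=C)C1=O | intermediate
5 | para-dienone: 2-hydroxy-3-(3-methylbut-2-enyl)-4-(3-methylbut-2-enyloxy)-6-oxocyclohexa-1,4-diene-1-carbaldehyde (racemic, transient) | O=CC1=C(O)C(CC=C(C)C)C(OCC=C(C)C)=CC1=O | intermediate
6 | 2,6-dihydroxy-3-(3-methylbut-2-enyl)-4-(3-methylbut-2-enyloxy)benzaldehyde | O=Cc1c(O)c(CC=C(C)C)c(OCC=C(C)C)cc1O | intermediate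
7 | 6-(tert-butyldimethylsilyloxy)-2-hydroxy-3-(3-methylbut-2-enyl)-4-(3-methylbut-2-enyloxy)benzaldehyde | O=Cc1c(O)c(CC=C(C)C)c(OCC=C(C)C)cc1O[Si](C)(C)C(C)(C)C | intermediate
8 | styrene | C=Cc1ccccc1 | starting material
9 | trimethyl orthoformate | COC(OC)OC | starting material
10 | dimethyl acetal of 7: 3-(tert-butyldimethylsilyloxy)-2-(dimethoxymethyl)-6-(3-methylbut-2-enyl)-5-(3-methylbut-2-enyloxy)phenol | COC(OC)c1c(O)c(CC=C(C)C)c(OCC=C(C)C)cc1O[Si](C)(C)C(C)(C)C | intermediate
11 | α-methoxy ortho-quinone methide from 10: 5-(tert-butyldimethylsilyloxy)-6-(methoxymethylidene)-2-(3-methylbut-2-enyl)-3-(3-methylbut-2-enyloxy)cyclohexa-2,4-dien-1-one (alkene geometry not assigned) | COC=C1C(=O)C(CC=C(C)C)=C(OCC=C(C)C)C=C1O[Si](C)(C)C(C)(C)C | intermediate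
12 | (2S,4S)-5-(tert-butyldimethylsilyloxy)-4-methoxy-7-(3-methylbut-2-enyloxy)-8-(3-methylbut-2-enyl)-2-phenylchroman (2,4-cis) | CC(C)=CCOc1cc(O[Si](C)(C)C(C)(C)C)c2c(c1CC=C(C)C)O[C@H](c1ccccc1)C[C@@H]2OC | intermediate
13 | (2S)-5-(tert-butyldimethylsilyloxy)-7-(3-methylbut-2-enyloxy)-8-(3-methylbut-2-enyl)-2-phenylchroman-4-ol (C4 undefined) | CC(C)=CCOc1cc(O[Si](C)(C)C(C)(C)C)c2c(c1CC=C(C)C)O[C@H](c1ccccc1)CC2O | intermediate
14 | (2S)-5-(tert-butyldimethylsilyloxy)-7-(3-methylbut-2-enyloxy)-8-(3-methylbut-2-enyl)-2-phenylchroman-4-one | CC(C)=CCOc1cc(O[Si](C)(C)C(C)(C)C)c2c(c1CC=C(C)C)O[C@H](c1ccccc1)CC2=O | intermediate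
15 | (2S)-5-hydroxy-7-(3-methylbut-2-enyloxy)-8-(3-methylbut-2-enyl)-2-phenylchroman-4-one | CC(C)=CCOc1cc(O)c2c(c1CC=C(C)C)O[C@H](c1ccccc1)CC2=O | target

## Step count and least certain steps

Total: 7 steps. Longest linear sequence: 7 steps (1 → 3 → 6 → 7 → 12 → 13 → 14 → 15); 2, 8 and 9 are purchased.

**Step 4 (key step, proposed new method).** What may go wrong: poor facial selectivity at C2, because unfunctionalised styrene offers the chiral anion no hydrogen-bonding handle. Ionisation of the acetal may also be slow with so weak an acid, and a prenyl alkene of a second substrate molecule may add to the cation, leading to oligomerisation. The fallback uses known chemistry, sets out from 7 and comes back to the route at 14. The same three components 7, 8 and 9 are combined under an achiral acid such as diphenyl phosphate, the known racemic process, which runs through 10 and 11 and should give racemic 5-(tert-butyldimethylsilyloxy)-4-methoxy-7-(3-methylbut-2-enyloxy)-8-(3-methylbut-2-enyl)-2-phenylchroman F1 as a mixture of C4 epimers. Hydrolysis as in step 5 would convert F1 into racemic 5-(tert-butyldimethylsilyloxy)-7-(3-methylbut-2-enyloxy)-8-(3-methylbut-2-enyl)-2-phenylchroman-4-ol F2 and oxidation as in step 6 would take F2 on to racemic 5-(tert-butyldimethylsilyloxy)-7-(3-methylbut-2-enyloxy)-8-(3-methylbut-2-enyl)-2-phenylchroman-4-one F3 as the substrate of a resolution. F3 is then resolved kinetically by asymmetric transfer hydrogenation with RuCl[(R,R)-TsDPEN](p-cymene) and HCO2H/Et3N, stopped near half conversion. The 2R ketone is expected to be reduced to the cis alcohol (2R,4R)-5-(tert-butyldimethylsilyloxy)-7-(3-methylbut-2-enyloxy)-8-(3-methylbut-2-enyl)-2-phenylchroman-4-ol F4 while the 2S ketone, which is 14, is left behind and separated from F4 by chromatography. The prenyl alkenes are inert to transfer hydrogenation; the cost is that at most half of the material is retained.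

**Step 2.** What may go wrong: enolisation of dienone 4 before the Cope shift would leave a reverse-prenyl group ortho to the freed oxygen, and partial rearrangement of the O4 ether cannot be ruled out; binding of the europium catalyst at the free chelated hydroxyl instead of the O6 ether may also slow the shift. The fallback sets out from 1 and comes back to the route at 6. 1 is C-prenylated directly with 2 in cold aqueous KOH, the classical nuclear alkylation of acylphloroglucinols, to give 2,4,6-trihydroxy-3-(3-methylbut-2-enyl)benzaldehyde F5 as the mono-C-alkylated product. The non-chelated 4-hydroxyl of F5 is then alkylated with one equivalent of 2 (K2CO3, acetone), which rejoins the route at 6.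

**Step 3.** What may go wrong: incomplete discrimination between the two formyl-flanking hydroxyls, leading to silylation at O2 or at both oxygens. The fallback sets out from 3, comes back to the route at 15 and removes the need for any silyl group. 3 itself is taken through the cycloaddition of step 4 with 8 and 9, its O6 prenyl ether masking the future O5. The acid should convert 3 into the acetal 2-(dimethoxymethyl)-3,5-bis(3-methylbut-2-enyloxy)phenol F6 and then, by loss of methanol, into the quinone methide 6-(methoxymethylidene)-3,5-bis(3-methylbut-2-enyloxy)cyclohexa-2,4-dien-1-one F7 to which 8 adds. The cycloadduct would be (2S,4S)-4-methoxy-5,7-bis(3-methylbut-2-enyloxy)-2-phenylchroman F8 with C2 set as in step 4. Hydrolysis as in step 5 would give (2S)-5,7-bis(3-methylbut-2-enyloxy)-2-phenylchroman-4-ol F9 and oxidation as in step 6 would give (2S)-5,7-bis(3-methylbut-2-enyloxy)-2-phenylchroman-4-one F10 as the substrate of the last step. The Eu(fod)3 para-Claisen–Cope shift is then run on F10 , the peri-chelated 5-O-prenyl ketone for which this rearrangement is established; it frees O5 and places the prenyl group at C8, arriving at 15. This sequence is kept in reserve because it moves the regiochemical uncertainty of the rearrangement, and a warm Lewis acid, onto late enantioenriched material.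

**Step 5.** What may go wrong: the C4 cation may lose a proton to give the flav-3-ene, or may be attacked by C6 of another molecule (oligomerisation), instead of being trapped by water. The fallback sets out from 12 and comes back to the route at 14 without passing through the carbinol. 12 is oxidised with DDQ in CH2Cl2/pH 7 buffer: hydride abstraction at the doubly activated C4–H gives the oxocarbenium ion, water adds, and the hemiketal collapses to the ketone 14. The risk to watch is competing oxidation at the allylic and benzylic positions of the prenyl groups.

## Further compounds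

F1 | step 4 | racemic 5-(tert-butyldimethylsilyloxy)-4-methoxy-7-(3-methylbut-2-enyloxy)-8-(3-methylbut-2-enyl)-2-phenylchroman (racemate, stereocentres undefined) | CC(C)=CCOc1cc(O[Si](C)(C)C(C)(C)C)c2c(c1CC=C(C)C)OC(c1ccccc1)CC2OC
F2 | step 4 | racemic 5-(tert-butyldimethylsilyloxy)-7-(3-methylbut-2-enyloxy)-8-(3-methylbut-2-enyl)-2-phenylchroman-4-ol (racemate, stereocentres undefined) | CC(C)=CCOc1cc(O[Si](C)(C)C(C)(C)C)c2c(c1CC=C(C)C)OC(c1ccccc1)CC2O
F3 | step 4 | racemic 5-(tert-butyldimethylsilyloxy)-7-(3-methylbut-2-enyloxy)-8-(3-methylbut-2-enyl)-2-phenylchroman-4-one | CC(C)=CCOc1cc(O[Si](C)(C)C(C)(C)C)c2c(c1CC=C(C)C)OC(c1ccccc1)CC2=O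
F4 | step 4 | (2R,4R)-5-(tert-butyldimethylsilyloxy)-7-(3-methylbut-2-enyloxy)-8-(3-methylbut-2-enyl)-2-phenylchroman-4-ol | CC(C)=CCOc1cc(O[Si](C)(C)C(C)(C)C)c2c(c1CC=C(C)C)O[C@@H](c1ccccc1)C[C@H]2O
F5 | step 2 | 2,4,6-trihydroxy-3-(3-methylbut-2-enyl)benzaldehyde | O=Cc1c(O)cc(O)c(CC=C(C)C)c1O
F6 | step 3 | 2-(dimethoxymethyl)-3,5-bis(3-methylbut-2-enyloxy)phenol (dimethyl acetal of 3, not isolated) | COC(OC)c1c(O)cc(OCC=C(C)C)cc1OCC=C(C)C
F7 | step 3 | 6-(methoxymethylidene)-3,5-bis(3-methylbut-2-enyloxy)cyclohexa-2,4-dien-1-one (alkene geometry not assigned, not isolated) | COC=C1C(=O)C=C(OCC=C(C)C)C=C1OCC=C(C)C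
F8 | step 3 | (2S,4S)-4-methoxy-5,7-bis(3-methylbut-2-enyloxy)-2-phenylchroman | CC(C)=CCOc1cc(OCC=C(C)C)c2c(c1)O[C@H](c1ccccc1)C[C@@H]2OC
F9 | step 3 | (2S)-5,7-bis(3-methylbut-2-enyloxy)-2-phenylchroman-4-ol (C4 undefined) | CC(C)=CCOc1cc(OCC=C(C)C)c2c(c1)O[C@H](c1ccccc1)CC2O
F10 | step 3 | (2S)-5,7-bis(3-methylbut-2-enyloxy)-2-phenylchroman-4-one | CC(C)=CCOc1cc(OCC=C(C)C)c2c(c1)O[C@H](c1ccccc1)CC2=O
F0 | step 5 | none | none
A1 | alternative 1 | 5-(methoxymethoxy)-7-(3-methylbut-2-enyloxy)-8-(3-methylbut-2-enyl)flavone | CC(C)=CCOc1cc(OCOC)c2c(c1CC=C(C)C)OC(c1ccccc1)=CC2=O
A2 | alternative 1 | 2-iodo-3-(methoxymethoxy)-5-(3-methylbut-2-enyloxy)-6-(3-methylbut-2-enyl)phenol | Oc1c(I)c(OCOC)cc(OCC=C(C)C)c1CC=C(C)C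
A3 | alternative 1 | phenylacetylene | C#Cc1ccccc1
A4 | alternative 1 | carbon monoxide | [C-]#[O+]
A5 | alternative 2 | (2S)-5-acetoxy-7-(3-methylbut-2-enyloxy)-8-(3-methylbut-2-enyl)flavanone | CC(C)=CCOc1cc(OC(C)=O)c2c(c1CC=C(C)C)O[C@H](c1ccccc1)CC2=O
A6 | alternative 2 | 1-[2-acetoxy-6-benzyloxy-4-(3-methylbut-2-enyloxy)-5-(3-methylbut-2-enyl)phenyl]-2-diazoethanone | [N-]=[N+]=CC(=O)c1c(OC(C)=O)cc(OCC=C(C)C)c(CC=C(C)C)c1OCc1ccccc1
A7 | alternative 3 | (2S)-5-(tert-butyldimethylsilyloxy)-7-(3-methylbut-2-enyloxy)-8-(3-methylbut-2-enyl)flavanone (identical with 14) | CC(C)=CCOc1cc(O[Si](C)(C)C(C)(C)C)c2c(c1CC=C(C)C)O[C@H](c1ccccc1)CC2=O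
A8 | alternative 3 | (3S)-3-[5-(tert-butyldimethylsilyloxy)-3-(3-methylbut-2-enyloxy)-2-(3-methylbut-2-enyl)phenoxy]-3-phenylpropanoic acid | OC(=O)C[C@@H](c1ccccc1)Oc1cc(O[Si](C)(C)C(C)(C)C)cc(OCC=C(C)C)c1CC=C(C)C
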